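All runs were generated by integration for an exercise, noise included.

The vessel is a stirred tank in which substrate goes two ways: it opens, or it pairs to homo dimer. You asked for a quick number and guessed that alpha's slow feed wins. I test that below.

| setting | larch | oak | theta | delta | alpha | gamma | zeta |
|---|---|---|---|---|---|---|---|
| substrate | 0.010 M | 0.010 M | 0.010 M (fed, over 8.0 min) | 0.010 M (in portions, 4, over 30 min) | 0.010 M (fed, over 30 min) | 0.010 M | 0.010 M |
| first nucleophile | 9.5 mM | 9.5 mM | 9.50 mM | 9.50 mM | 9.50 mM | 9.50 mM | 9.50 mM |
| second nucleophile | 10 mM | 10 mM | 10.0 mM | 10.0 mM | 10.0 mM | 10.0 mM (fed, over 30 min) | 10.0 mM |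
| capture agent | 10 mM | 15 mM | 10.0 mM | 10.0 mM | 10.0 mM | 10.0 mM | 10.0 mM |
| remark | run made earlier | run made earlier | all else is in the flask from the start; the feed brings no volume worth counting | first portion at the start, last at 30 min | all else is in the flask from the start; the feed brings no volume worth counting | all else is in the flask from the start; the feed brings no volume worth counting | everything together at the start |
| time |  |  | 40 min | 40 min | 40 min | 40 min | 40 min |
- larch (time / min: target / %): 5.00: 9.6; 10.0: 10.7; 15.0: 11.3; 20.0: 11.6; 25.0: 11.3
- oak (time / min: target / %): 0.667: 3.8; 1.33: 5.7; 2.50: 7.7; 4.00: 8.6; 8.00: 10.1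

(each reading ± 0.3 percentage points)
- the flask with the highest amount of target, in percent of the substrate charged ("all alike" if they lie within 1.5 percentage points) (theta / delta / alpha / gamma / zeta / all alike)
- final target, as a percentage of the substrate charged, in theta
- final target, as a percentage of the substrate charged, in delta
- final target, as a percentage of the substrate charged, in alpha
- final target, as a percentage of the substrate charged, in gamma
- final target, as a percentage of the substrate charged, in zeta
- a species is counted by the substrate in it: one homo dimer counts as two
- steps under discussion: 2 substrate -> homo dimer; first nucleophile + open intermediate -> target; substrate <-> open intermediate; second nucleophile + open intermediate -> other capture product; open intermediate + capture agent -> trapped intermediate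

Let s be substrate as a fraction of the charge, lost as ds/dt = −a·s − b·s·s, where a is opening and b is the homo dimer term. Early on, s follows a second-order decay, so the target slope falls as the inverse of (1 + b·t). I read two slopes from oak, neglecting its extra capture agent:

slope 0.0570 min⁻¹ at 0.334 min; slope 0.0287 min⁻¹ at 0.999 min

b = 2.94 min⁻¹

r = 0.113 min⁻¹

Here r is the target made per minute per unit of standing substrate, so target equals r times the area under s. With a scatter of 0.3 percentage points, these are rough readings.

In a batch, the area under s to the end is ln(1 + b/a)/b. Larch has zeta's charges, so I set r times that area equal to its reading of 11.6% at 20.0 min, which gives a = 0.150 min⁻¹. During a feed, s holds where a·s + b·s·s equals the inverse feed time: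

alpha: s = 0.0839, target = r·s·t = 28.4%

Theta's shorter feed gives 16.4%. Both figures leave out the substrate that still stands when the feed ends. So I expect alpha to give more target than zeta. Gamma I leave open, since these readings do not separate the two nucleophiles. Delta I do not reckon here.

The forecast names alpha, with 20.5%, 23.5%, 29%, 14% and 11.5% for theta, delta, alpha, gamma and zeta: “Feeding keeps s low, which starves dimerisation”.

The flasks give 19.1%, 23.0%, 27.3%, 15.6% and 11.5% in that order, and alpha is highest.

    2 substrate → homo dimer (k = 2.10 M⁻¹ s⁻¹)
    first nucleophile + open intermediate → target (k = 160 M⁻¹ s⁻¹)
    substrate ⇌ open intermediate (K = 0.00540, k = 0.00370 s⁻¹)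
    second nucleophile + open intermediate → other capture product (k = 86.0 M⁻¹ s⁻¹)
    open intermediate + capture agent → trapped intermediate (k = 7.50 M⁻¹ s⁻¹)

In zeta, the homo dimer step has done half of its turnover up to 40 min by 0.289 min, and the opening step has done the same by 1.30 min. In alpha, substrate averages 8.03 × 10⁻⁴ M over the first 30 min. That mean, with r, gives 27.2% for those minutes, with the time after the feed not counted.

One neighbour is like zeta but with 0.024 M of first nucleophile. With the constants, the target's share of the three captures at the charged amounts (the selectivity) is 61.9% in zeta and 80.4% in this neighbour. Scaling r by that ratio and keeping the area read from larch gives 15.1%. The computed flask gives 16.3%.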